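**Retrosynthetic overview**
- Last C–C bond: C3–C4 of the pentadienyl linker, by palladium-carbene coupling of a C10 α-methyl aldehyde (as its tosylhydrazone/diazo form, so the aldehyde carbon acts as donor) with a C10 (E)-alkenyl iodide. The same step creates the C2=C3 alkene by β-hydride elimination; desilylation then gives the target.
- Alkenyl iodide ⇐ Takai iodoolefination ⇐ oxane aldehyde ⇐ ozonolysis ⇐ vinyl bromo-oxane ⇐ bromoetherification of (S)-linalool.
- Aldehyde ⇐ hydroboration/oxidation of the isopropenyl group ⇐ silylated cis-bromohydrin ⇐ SN2 inversion at C2 of (1S,2S,4R)-limonene-1,2-diol.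
- Rings: the cyclohexane is bought intact from the chiral pool; the oxane is the only ring made, closed in step 1 before fragment union.

Assumption: (S)-(+)-linalool and (1S,2S,4R)-(+)-limonene-1,2-diol are purchased in high enantiomeric purity.

**Step 1**
Reactants: 1 (S)-(+)-linalool [(3S)-3,7-dimethylocta-1,6-dien-3-ol]
Product: 2 (3R,6S)-3-bromo-6-ethenyl-2,2,6-trimethyloxane
Conditions: TBCO (1.1 equiv), MeNO2, 0 °C → rt, dark; chromatography
Reagents that add atoms: 2,4,4,6-tetrabromocyclohexa-2,5-dien-1-one (TBCO), O=C1C(Br)=CC(Br)(Br)C=C1Br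
Why: Bromoetherification (bromonium-triggered 6-endo Markovnikov cyclisation) in which the tertiary hydroxyl opens the bromonium ion at the tertiary carbon anti to bromine through a chair with equatorial Br; C6 comes unchanged from 1, whereas C3 is formed with little bias (about 1:1 with the 3S epimer, plus 5-exo oxolanes), so the 3R isomer (Br cis to the C6 methyl) is isolated by chromatography.

**Step 2**
Reactants: 2 (3R,6S)-3-bromo-6-ethenyl-2,2,6-trimethyloxane
Product: 4 (2S,5R)-5-bromo-2,6,6-trimethyloxane-2-carbaldehyde, via ozonide 3 (not isolated)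
Conditions: O3, CH2Cl2, −78 °C; then PPh3, −78 °C → rt
Reagents that add atoms: ozone, [O-][O+]=O
Why: Ozonolysis with reductive work-up (Criegee mechanism) cleaves the only alkene to a non-enolisable α-alkoxy aldehyde and touches neither stereocentre.

**Step 3**
Reactants: 4 (2S,5R)-5-bromo-2,6,6-trimethyloxane-2-carbaldehyde
Product: 5 (3R,6S)-3-bromo-6-[(E)-2-iodoethenyl]-2,2,6-trimethyloxane
Conditions: CrCl2 (6 equiv), CHI3 (2 equiv), THF, 0 °C → rt
Reagents that add atoms: iodoform, IC(I)I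
Why: Takai iodoolefination, in which the geminal dichromium reagent from CHI3 and CrCl2 adds to the aldehyde and eliminates to the E-alkenyl iodide (E strongly favoured for α-quaternary aldehydes), while the unactivated secondary bromide is inert to CrCl2.

**Step 4**
Reactants: 6 (1S,2S,4R)-limonene-1,2-diol [(1S,2S,4R)-1-methyl-4-(prop-1-en-2-yl)cyclohexane-1,2-diol]
Product: 8 (1S,2S,5R)-2-methyl-5-(prop-1-en-2-yl)-2-(triethylsilyloxy)cyclohexyl chloromethanesulfonate, via hydroxy monochlate 7 (not isolated)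
Conditions: ClCH2SO2Cl, pyridine, CH2Cl2, 0 °C; then 2,6-lutidine, TESOTf, −40 → 0 °C
Reagents that add atoms: chloromethanesulfonyl chloride, ClCS(=O)(=O)Cl; triethylsilyl trifluoromethanesulfonate, CC[Si](CC)(CC)OS(=O)(=O)C(F)(F)F
Why: Chemoselective O-sulfonylation of the secondary axial hydroxyl followed in the same flask by O-silylation of the tertiary hydroxyl; no stereocentre is touched, and the silyl ether suppresses epoxide formation by the anti oxygen in step 5 and masks the alcohol from the base of step 7.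

**Step 5**
Reactants: 8 (1S,2S,5R)-2-methyl-5-(prop-1-en-2-yl)-2-(triethylsilyloxy)cyclohexyl chloromethanesulfonate
Product: 9 {[(1S,2R,4R)-2-bromo-1-methyl-4-(prop-1-en-2-yl)cyclohexyl]oxy}triethylsilane
Conditions: LiBr (5 equiv), DMF, 50 °C
Reagents that add atoms: lithium bromide, [Li+].[Br-]
Why: SN2 displacement with Walden inversion, in which bromide attacks the backside of the axial chloromethanesulfonate to give the equatorial C2 bromide cis to the C1 oxygen (2S → 2R), which is the cis-bromohydrin configuration of the target.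

**Step 6**
Reactants: 9 {[(1S,2R,4R)-2-bromo-1-methyl-4-(prop-1-en-2-yl)cyclohexyl]oxy}triethylsilane
Product: 12 2-[(1R,3R,4S)-3-bromo-4-methyl-4-(triethylsilyloxy)cyclohexyl]propanal, via trialkylborane 10 (not isolated), via trialkyl borate 11 (not isolated)
Conditions: BH3·THF (0.4 equiv), THF, 0 °C → rt; then NMO (excess), Pr4N[RuO4] (5 mol %), 4 Å MS, CH2Cl2, rt
Reagents that add atoms: N-methylmorpholine N-oxide, C[N+]1([O-])CCOCC1
Why: Anti-Markovnikov hydroboration of the 1,1-disubstituted alkene followed by one-pot amine-oxide oxidation of the C–B bonds and Ley–Griffith perruthenate oxidation gives the aldehyde; the new methine centre forms as both epimers, which does not matter because it becomes sp2 in step 7.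

**Step 7**
Reactants: 12 2-[(1R,3R,4S)-3-bromo-4-methyl-4-(triethylsilyloxy)cyclohexyl]propanal; 5 (3R,6S)-3-bromo-6-[(E)-2-iodoethenyl]-2,2,6-trimethyloxane
Product: 15 {[(1S,2R,4R)-2-bromo-4-{(2E,4E)-5-[(2S,5R)-5-bromo-2,6,6-trimethyloxan-2-yl]penta-2,4-dien-2-yl}-1-methylcyclohexyl]oxy}triethylsilane, via tosylhydrazone 13 (not isolated), via diazoalkane 14 (not isolated)
Conditions: TsNHNH2 (1.05 equiv), dioxane, 60 °C; then 5 (1.0 equiv), Pd2(dba)3 (2.5 mol %), XPhos (10 mol %), LiOtBu (2.4 equiv), 90 °C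
Reagents that add atoms: none
Why: Barluenga palladium-carbene cross-coupling, in which the aldehyde carbon of 12, normally an acceptor, is converted through 13 into the diazo carbon of 14 and so acts as a donor (a reversed-polarity d1 carbon) towards the alkenyl–Pd–I species formed from 5 and zerovalent palladium; migratory insertion of the alkenyl group into the palladium carbene forms the C3–C4 bond as a π-allylpalladium, syn β-hydride elimination of the only available hydrogen gives the C2=C3 alkene with the cyclohexyl group away from the chain (E), and the E geometry of 5 is kept in the syn-allyl.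

**Step 8**
Reactants: 15 {[(1S,2R,4R)-2-bromo-4-{(2E,4E)-5-[(2S,5R)-5-bromo-2,6,6-trimethyloxan-2-yl]penta-2,4-dien-2-yl}-1-methylcyclohexyl]oxy}triethylsilane
Product: 16 (1S,2R,4R)-2-bromo-4-{(2E,4E)-5-[(2S,5R)-5-bromo-2,6,6-trimethyloxan-2-yl]penta-2,4-dien-2-yl}-1-methylcyclohexan-1-ol
Conditions: HF·pyridine, pyridine, THF, 0 °C → rt
Reagents that add atoms: none
Why: Fluoride-driven desilylation (Si–F bond formation) under buffered, non-basic conditions frees the tertiary alcohol without ionising the dienylic ether or triggering semipinacol ring contraction of the cis-bromohydrin, and no stereocentre is affected.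

**Compound list**
1 | (S)-(+)-linalool, (3S)-3,7-dimethylocta-1,6-dien-3-ol | C=C[C@@](C)(O)CCC=C(C)C | starting material
2 | (3R,6S)-3-bromo-6-ethenyl-2,2,6-trimethyloxane | C=C[C@]1(C)CC[C@@H](Br)C(C)(C)O1 | intermediate
3 | ozonide of 2, (3R,6S)-3-bromo-2,2,6-trimethyl-6-(1,2,4-trioxolan-3-yl)oxane (both epimers at the trioxolane carbon) | C1(OCOO1)[C@]2(C)CC[C@@H](Br)C(C)(C)O2 | intermediate
4 | (2S,5R)-5-bromo-2,6,6-trimethyloxane-2-carbaldehyde | O=C[C@]1(C)CC[C@@H](Br)C(C)(C)O1 | intermediate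
5 | (3R,6S)-3-bromo-6-[(E)-2-iodoethenyl]-2,2,6-trimethyloxane | I/C=C/[C@]1(C)CC[C@@H](Br)C(C)(C)O1 | intermediate
6 | (1S,2S,4R)-limonene-1,2-diol, (1S,2S,4R)-1-methyl-4-(prop-1-en-2-yl)cyclohexane-1,2-diol | CC(=C)[C@@H]1CC[C@](C)(O)[C@@H](O)C1 | starting material
7 | (1S,2S,5R)-2-hydroxy-2-methyl-5-(prop-1-en-2-yl)cyclohexyl chloromethanesulfonate | CC(=C)[C@@H]1CC[C@](C)(O)[C@@H](OS(=O)(=O)CCl)C1 | intermediate
8 | (1S,2S,5R)-2-methyl-5-(prop-1-en-2-yl)-2-(triethylsilyloxy)cyclohexyl chloromethanesulfonate | CC(=C)[C@@H]1CC[C@](C)(O[Si](CC)(CC)CC)[C@@H](OS(=O)(=O)CCl)C1 | intermediate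
9 | {[(1S,2R,4R)-2-bromo-1-methyl-4-(prop-1-en-2-yl)cyclohexyl]oxy}triethylsilane | CC(=C)[C@@H]1CC[C@](C)(O[Si](CC)(CC)CC)[C@H](Br)C1 | intermediate
10 | tris{2-[(1R,3R,4S)-3-bromo-4-methyl-4-(triethylsilyloxy)cyclohexyl]propyl}borane (epimers at each propyl C2) | B(CC(C)[C@@H]1CC[C@](C)(O[Si](CC)(CC)CC)[C@H](Br)C1)(CC(C)[C@@H]1CC[C@](C)(O[Si](CC)(CC)CC)[C@H](Br)C1)CC(C)[C@@H]1CC[C@](C)(O[Si](CC)(CC)CC)[C@H](Br)C1 | intermediate
11 | tris{2-[(1R,3R,4S)-3-bromo-4-methyl-4-(triethylsilyloxy)cyclohexyl]propyl} borate (epimers at each propyl C2) | B(OCC(C)[C@@H]1CC[C@](C)(O[Si](CC)(CC)CC)[C@H](Br)C1)(OCC(C)[C@@H]1CC[C@](C)(O[Si](CC)(CC)CC)[C@H](Br)C1)OCC(C)[C@@H]1CC[C@](C)(O[Si](CC)(CC)CC)[C@H](Br)C1 | intermediate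
12 | 2-[(1R,3R,4S)-3-bromo-4-methyl-4-(triethylsilyloxy)cyclohexyl]propanal (both C2 epimers) | O=CC(C)[C@@H]1CC[C@](C)(O[Si](CC)(CC)CC)[C@H](Br)C1 | intermediate
13 | N'-[(1E)-2-{(1R,3R,4S)-3-bromo-4-methyl-4-(triethylsilyloxy)cyclohexyl}propylidene]-4-methylbenzenesulfonohydrazide | Cc1ccc(cc1)S(=O)(=O)N/N=C/C(C)[C@@H]1CC[C@](C)(O[Si](CC)(CC)CC)[C@H](Br)C1 | intermediate
14 | {[(1S,2R,4R)-2-bromo-4-(1-diazopropan-2-yl)-1-methylcyclohexyl]oxy}triethylsilane | [N-]=[N+]=CC(C)[C@@H]1CC[C@](C)(O[Si](CC)(CC)CC)[C@H](Br)C1 | intermediate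
15 | {[(1S,2R,4R)-2-bromo-4-{(2E,4E)-5-[(2S,5R)-5-bromo-2,6,6-trimethyloxan-2-yl]penta-2,4-dien-2-yl}-1-methylcyclohexyl]oxy}triethylsilane | C/C(=C\C=C\[C@]1(C)CC[C@@H](Br)C(C)(C)O1)[C@@H]1CC[C@](C)(O[Si](CC)(CC)CC)[C@H](Br)C1 | intermediate
16 | (1S,2R,4R)-2-bromo-4-{(2E,4E)-5-[(2S,5R)-5-bromo-2,6,6-trimethyloxan-2-yl]penta-2,4-dien-2-yl}-1-methylcyclohexan-1-ol | C/C(=C\C=C\[C@]1(C)CC[C@@H](Br)C(C)(C)O1)[C@@H]1CC[C@](C)(O)[C@H](Br)C1 | target

**Totals**
Total steps: 8. Longest linear sequence: 5 (steps 4, 5, 6, 7, 8; the linalool branch, steps 1, 2, 3, 7, 8, is equally long).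

**Three steps most likely to fail**

Step 1. The bromonium cyclisation gives roughly equal C3 epimers and competing 5-exo oxolanes, so the yield of 2 is low. The fallback sets out from 1 and comes back at 2 by mercury-templated ring closure followed by halogen exchange. Compound 1 is cyclised with Hg(OCOCF3)2 in MeNO2 at 0 °C and the salt exchanged with aqueous NaCl to give chloro[(3R,6S)-6-ethenyl-2,2,6-trimethyloxan-3-yl]mercury F1. Oxymercuration is reversible and strictly Markovnikov, so only the six-membered ether forms, and the C3 epimers of the crystalline chloromercurial can be equilibrated and separated. Bromodemercuration of F1 with Br2 and LiBr in pyridine at 0 °C (retention) then gives 2.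

Step 5. The SN2 reaction is at a secondary carbon next to a fully substituted one, so halide-induced E2 to the allylic silyl ether, or no reaction, may win. The fallback sets out from 6 and comes back at 9, using a tethered electrophile instead of an open sulfonate. SOCl2 and pyridine in CH2Cl2 at 0 °C convert 6 into the cyclic sulfite (3aS,6R,7aS)-3a-methyl-6-(prop-1-en-2-yl)hexahydro-1,3,2-benzodioxathiole 2-oxide F2, in which neither oxygen can act as a neighbouring group. LiBr in DMF at 90 °C opens it at the secondary carbon with inversion to lithium (1S,2R,4R)-2-bromo-1-methyl-4-(prop-1-en-2-yl)cyclohexyl sulfite F3. Dilute H2SO4 work-up gives (1S,2R,4R)-2-bromo-1-methyl-4-(prop-1-en-2-yl)cyclohexan-1-ol F4. TESOTf and 2,6-lutidine then give 9.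

Step 7. LiOtBu at 90 °C with two secondary bromides, loss of the non-stabilised diazoalkane 14 by 1,2-hydrogen shift or azine formation, and incomplete E selectivity at the new trisubstituted alkene are the dangers. The fallback sets out from 12 and 5 and comes back at 15, with an acyl-donor coupling at room temperature followed by base-free elimination. Compounds 12 and 5 are joined by nickel/photoredox hydrogen-atom-transfer acylation, in which the acyl radical from the aldehyde C–H is captured by nickel and coupled with the alkenyl iodide (NiBr2(dtbbpy), Ir[dF(CF3)ppy]2(dtbbpy)PF6, quinuclidine, K2CO3, dioxane, blue light, rt). This gives the enone (1E)-4-[(1R,3R,4S)-3-bromo-4-methyl-4-(triethylsilyloxy)cyclohexyl]-1-[(2S,5R)-5-bromo-2,6,6-trimethyloxan-2-yl]pent-1-en-3-one F5. NaBH4 with CeCl3·7H2O in MeOH gives the allylic alcohol (1E)-4-[(1R,3R,4S)-3-bromo-4-methyl-4-(triethylsilyloxy)cyclohexyl]-1-[(2S,5R)-5-bromo-2,6,6-trimethyloxan-2-yl]pent-1-en-3-ol F6. ClCO2Me and pyridine give the methyl carbonate of that alcohol F7. Pd(PPh3)4 in dioxane at 80 °C ionises F7 to the same π-allylpalladium species as in step 7, which loses its only β-hydrogen to give 15.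

**Further compounds**
F1 | step 1 | chloro[(3R,6S)-6-ethenyl-2,2,6-trimethyloxan-3-yl]mercury | C=C[C@]1(C)CC[C@@H]([Hg]Cl)C(C)(C)O1
F2 | step 5 | (3aS,6R,7aS)-3a-methyl-6-(prop-1-en-2-yl)hexahydro-1,3,2-benzodioxathiole 2-oxide | CC(=C)[C@@H]1CC[C@]2(C)OS(=O)O[C@H]2C1
F3 | step 5 | lithium (1S,2R,4R)-2-bromo-1-methyl-4-(prop-1-en-2-yl)cyclohexyl sulfite | CC(=C)[C@@H]1CC[C@](C)(OS(=O)[O-])[C@H](Br)C1.[Li+]
F4 | step 5 | (1S,2R,4R)-2-bromo-1-methyl-4-(prop-1-en-2-yl)cyclohexan-1-ol | CC(=C)[C@@H]1CC[C@](C)(O)[C@H](Br)C1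
F5 | step 7 | (1E)-4-[(1R,3R,4S)-3-bromo-4-methyl-4-(triethylsilyloxy)cyclohexyl]-1-[(2S,5R)-5-bromo-2,6,6-trimethyloxan-2-yl]pent-1-en-3-one | CC(C(=O)/C=C/[C@]1(C)CC[C@@H](Br)C(C)(C)O1)[C@@H]1CC[C@](C)(O[Si](CC)(CC)CC)[C@H](Br)C1
F6 | step 7 | (1E)-4-[(1R,3R,4S)-3-bromo-4-methyl-4-(triethylsilyloxy)cyclohexyl]-1-[(2S,5R)-5-bromo-2,6,6-trimethyloxan-2-yl]pent-1-en-3-ol | CC(C(O)/C=C/[C@]1(C)CC[C@@H](Br)C(C)(C)O1)[C@@H]1CC[C@](C)(O[Si](CC)(CC)CC)[C@H](Br)C1
F7 | step 7 | (1E)-4-[(1R,3R,4S)-3-bromo-4-methyl-4-(triethylsilyloxy)cyclohexyl]-1-[(2S,5R)-5-bromo-2,6,6-trimethyloxan-2-yl]pent-1-en-3-yl methyl carbonate | CC(C(OC(=O)OC)/C=C/[C@]1(C)CC[C@@H](Br)C(C)(C)O1)[C@@H]1CC[C@](C)(O[Si](CC)(CC)CC)[C@H](Br)C1
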